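**Retrosynthetic overview**

1. Feature used: in isoflavan 18 the C4a–C4 bond (ring A to ring C) and the C3'–C4'' bond (ring B to pyran ring D) each lie ortho to an aryl ether oxygen, and the C5 and C8a oxygens of ring A are equivalent until one of them is methylated.
2. 18 ⇐ ring C closed last at O1–C2 (Mitsunobu) from triphenol alcohol 17 ⇐ MOM removal and asymmetric hydroboration–oxidation (sets C3) of 1,1-disubstituted alkene 14 ⇐ O-methylation of phenol 13.
3. 13 ⇐ one heating of bis-ether 10: ring-A 2-arylallyl ether Claisen shift (C4a–C4) plus ring-B propargyl Claisen shift, [1,5]-hydrogen shift and oxa-6π closure (C3'–C4'', O2'–C2'', ring D).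
4. 10 ⇐ Wittig methylenation of α-aryloxy ketone 9 ⇐ bromoketone 6 + 3,5-bis(methoxymethoxy)phenol 8; 6 from 2,4-dihydroxyacetophenone 1 and 3-chloro-3-methylbut-1-yne 3, 8 from phloroglucinol 7.
5. Ring order: rings A and B are bought, ring D forms in step 7, ring C in step 12.

Key step: step 7

Assumption: isoflavan numbering is used (O1, C2, C3, C4, C4a, C5 to C8a; ring B primed; ring D double-primed). The antipode of the oxazoline ligand in step 9 that delivers the R boronate is to be fixed on a first small run, both antipodes being accessible from the two enantiomers of the amino alcohol.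

**Route**

Step 1
Reactants: 1 2,4-dihydroxyacetophenone
Product: 2 1-[2-hydroxy-4-(methoxymethoxy)phenyl]ethan-1-one
Conditions: MOMCl (1.1 equiv), K2CO3, acetone, 0 °C to rt
Reagents that add atoms: chloromethyl methyl ether, COCCl
Why: Williamson-type O-alkylation should be selective for the 4-hydroxyl, because the 2-hydroxyl is hydrogen-bonded to the ketone and is the poorer nucleophile.

Step 2
Reactants: 2 1-[2-hydroxy-4-(methoxymethoxy)phenyl]ethan-1-one; 3 3-chloro-3-methylbut-1-yne
Product: 4 1-[4-(methoxymethoxy)-2-[(2-methylbut-3-yn-2-yl)oxy]phenyl]ethan-1-one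
Conditions: DBU, CuCl2·2H2O (cat.), MeCN, 0 °C to rt
Reagents that add atoms: none
Why: Copper-catalysed propargylic substitution, in which DBU breaks the hydrogen bond by deprotonating the phenol and the copper acetylide of 3 ionises to an allenylidene that the phenoxide captures at the tertiary carbon.

Step 3
Reactants: 4 1-[4-(methoxymethoxy)-2-[(2-methylbut-3-yn-2-yl)oxy]phenyl]ethan-1-one
Product: 6 2-bromo-1-[4-(methoxymethoxy)-2-[(2-methylbut-3-yn-2-yl)oxy]phenyl]ethan-1-one, via trimethylsilyl enol ether 5 (not isolated)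
Conditions: LiN(SiMe3)2 (1.05 equiv), THF, −78 °C; Me3SiCl; then NBS, THF, −78 to 0 °C
Reagents that add atoms: N-bromosuccinimide, O=C1CCC(=O)N1Br; chlorotrimethylsilane, C[Si](C)(C)Cl (silyl group of 5 only)
Why: α-Bromination through the silyl enol ether, in which the amide base forms the methyl ketone enolate in preference to deprotonating the less acidic alkyne C–H, and NBS then brominates the enol ether under neutral conditions that spare the MOM acetal, the alkyne and the arene.

Step 4
Reactants: 7 phloroglucinol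
Product: 8 3,5-bis(methoxymethoxy)phenol
Conditions: MOMCl (2.0 equiv), i-Pr2NEt, DMF, 0 °C to rt; chromatography
Reagents that add atoms: chloromethyl methyl ether, COCCl
Why: Statistical bis-O-alkylation of the threefold-symmetric triol, from which the mono- and tris-ethers are removed by chromatography.

Step 5
Reactants: 6 2-bromo-1-[4-(methoxymethoxy)-2-[(2-methylbut-3-yn-2-yl)oxy]phenyl]ethan-1-one; 8 3,5-bis(methoxymethoxy)phenol
Product: 9 2-[3,5-bis(methoxymethoxy)phenoxy]-1-[4-(methoxymethoxy)-2-[(2-methylbut-3-yn-2-yl)oxy]phenyl]ethan-1-one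
Conditions: K2CO3, acetone, rt
Reagents that add atoms: none
Why: Williamson ether synthesis by SN2 displacement of the activated phenacyl bromide, with O-alkylation of the potassium phenoxide favoured in a polar aprotic solvent.

Step 6
Reactants: 9 2-[3,5-bis(methoxymethoxy)phenoxy]-1-[4-(methoxymethoxy)-2-[(2-methylbut-3-yn-2-yl)oxy]phenyl]ethan-1-one
Product: 10 1-{3-[3,5-bis(methoxymethoxy)phenoxy]prop-1-en-2-yl}-4-(methoxymethoxy)-2-[(2-methylbut-3-yn-2-yl)oxy]benzene
Conditions: Ph3PCH3Br (1.5 equiv), KOtBu (1.4 equiv), THF, 0 °C to rt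
Reagents that add atoms: methyltriphenylphosphonium bromide, C[P+](c1ccccc1)(c1ccccc1)c1ccccc1.[Br-]
Why: Wittig methylenation of the aryl ketone with the non-stabilised ylide, the base being kept below the amount of phosphonium salt so that no free alkoxide is left to act on the alkyne C–H or the α-aryloxy ketone.

Step 7
Reactants: 10 1-{3-[3,5-bis(methoxymethoxy)phenoxy]prop-1-en-2-yl}-4-(methoxymethoxy)-2-[(2-methylbut-3-yn-2-yl)oxy]benzene
Product: 13 3,5-bis(methoxymethoxy)-2-{2-[5-(methoxymethoxy)-2,2-dimethyl-2H-chromen-8-yl]prop-2-en-1-yl}phenol, via ortho-quinone methide 11 (not isolated), via chromenyl allyl ether 12 (not isolated)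
Conditions: PhNEt2 (dilute), 200 °C, sealed tube, Ar
Reagents that add atoms: none
Why: On ring B the 1,1-dimethylpropargyl ether should undergo a [3,3] shift to C3', and enolisation followed by a [1,5]-hydrogen shift leads to ortho-quinone methide 11, which closes to chromene 12; on ring A the 2-arylallyl ether then undergoes a [3,3] shift that joins the allyl terminus to C4a (the C4a–C4 bond) and tautomerisation restores the phenol in 13. The closest known reactions are the aromatic Claisen rearrangement of aryl allyl ethers and the thermal conversion of aryl 1,1-dimethylpropargyl ethers into 2,2-dimethyl-2H-chromenes, here run in a single heating period, the propargyl ether being expected to react first. Ring D closes by a thermally allowed disrotatory oxa-6π electrocyclisation of the Z-configured dienone 11, which forms O2'–C2'' after the sigmatropic shift has formed C3'–C4''. No stereocentre is created, and C3 is set later on the 1,1-disubstituted alkene that this step leaves in place. Only regioselectivity is required: the two ortho carbons of ring A are equivalent by the symmetry of the 3,5-bis(methoxymethoxy)phenyl ether, and on ring B C1' is substituted, so only the shift to C3' can end in rearomatisation. The amine solvent buffers the liberated phenol, which should keep it from adding to the 1,1-disubstituted alkene and keep the MOM acetals intact.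

Step 8
Reactants: 13 3,5-bis(methoxymethoxy)-2-{2-[5-(methoxymethoxy)-2,2-dimethyl-2H-chromen-8-yl]prop-2-en-1-yl}phenol
Product: 14 8-{3-[2-methoxy-4,6-bis(methoxymethoxy)phenyl]prop-1-en-2-yl}-5-(methoxymethoxy)-2,2-dimethyl-2H-chromene
Conditions: MeI, K2CO3, DMF, rt
Reagents that add atoms: iodomethane, CI
Why: Williamson O-methylation of the only free phenol fixes this oxygen as the C5 methoxy and so differentiates the two formerly equivalent ring-A oxygens.

Step 9
Reactants: 14 8-{3-[2-methoxy-4,6-bis(methoxymethoxy)phenyl]prop-1-en-2-yl}-5-(methoxymethoxy)-2,2-dimethyl-2H-chromene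
Product: 15 2-{(2R)-3-[2-methoxy-4,6-bis(methoxymethoxy)phenyl]-2-[5-(methoxymethoxy)-2,2-dimethyl-2H-chromen-8-yl]propyl}-4,4,5,5-tetramethyl-1,3,2-dioxaborolane
Conditions: CoCl2 (cat.), chiral iminopyridine–oxazoline ligand (2,6-diisopropylphenyl ketimine, tert-butyl oxazoline; cat.), NaBEt3H (cat.), HBpin, THF, rt
Reagents that add atoms: pinacolborane, CC1(C)OBOC1(C)C
Why: Cobalt-catalysed anti-Markovnikov asymmetric hydroboration of a 1,1-disubstituted aryl alkene, in which C3 is set under catalyst control in the enantio-determining insertion of the alkene into the cobalt hydride within the pocket of the chiral ligand, while the cis-disubstituted chromene alkene beside the gem-dimethyl carbon should be much less reactive.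

Step 10
Reactants: 15 2-{(2R)-3-[2-methoxy-4,6-bis(methoxymethoxy)phenyl]-2-[5-(methoxymethoxy)-2,2-dimethyl-2H-chromen-8-yl]propyl}-4,4,5,5-tetramethyl-1,3,2-dioxaborolane
Product: 16 (2R)-3-[2-methoxy-4,6-bis(methoxymethoxy)phenyl]-2-[5-(methoxymethoxy)-2,2-dimethyl-2H-chromen-8-yl]propan-1-ol
Conditions: H2O2 (30% aq.), NaOH, THF, 0 °C to rt
Reagents that add atoms: hydrogen peroxide, OO
Why: Alkaline peroxide oxidation of the primary C–B bond proceeds by 1,2-migration on boron and does not touch the stereocentre on the neighbouring carbon.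

Step 11
Reactants: 16 (2R)-3-[2-methoxy-4,6-bis(methoxymethoxy)phenyl]-2-[5-(methoxymethoxy)-2,2-dimethyl-2H-chromen-8-yl]propan-1-ol
Product: 17 4-[(2R)-3-hydroxy-2-(5-hydroxy-2,2-dimethyl-2H-chromen-8-yl)propyl]-5-methoxybenzene-1,3-diol
Conditions: HCl (dilute, in MeOH), 40 °C; used directly
Reagents that add atoms: none
Why: Acid-catalysed acetal exchange with methanol removes the three aryl MOM ethers as dimethoxymethane, and dilute acid at mild temperature is chosen to spare the electron-rich chromene alkene and the aryl methyl ether.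

Step 12
Reactants: 17 4-[(2R)-3-hydroxy-2-(5-hydroxy-2,2-dimethyl-2H-chromen-8-yl)propyl]-5-methoxybenzene-1,3-diol
Product: 18 (3R)-3-(5-hydroxy-2,2-dimethyl-2H-chromen-8-yl)-5-methoxy-3,4-dihydro-2H-chromen-7-ol
Conditions: PPh3, DIAD, THF (0.01 M), 0 °C to rt
Reagents that add atoms: none
Why: Intramolecular Mitsunobu etherification, in which the oxyphosphonium of the primary alcohol is displaced by the one phenol that can reach it through a six-membered (6-exo-tet) transition state, the C8a hydroxyl, so ring C closes at C2 without touching C3 and dilution suppresses intermolecular alkylation of the C7 and C4' phenols.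

**Compound list**

1 | 2,4-dihydroxyacetophenone | CC(=O)c1ccc(O)cc1O | starting material
2 | 1-[2-hydroxy-4-(methoxymethoxy)phenyl]ethan-1-one | CC(=O)c1ccc(OCOC)cc1O | intermediate
3 | 3-chloro-3-methylbut-1-yne | C#CC(C)(C)Cl | starting material
4 | 1-[4-(methoxymethoxy)-2-[(2-methylbut-3-yn-2-yl)oxy]phenyl]ethan-1-one | CC(=O)c1ccc(OCOC)cc1OC(C)(C)C#C | intermediate
5 | trimethylsilyl enol ether of 4, {1-[4-(methoxymethoxy)-2-[(2-methylbut-3-yn-2-yl)oxy]phenyl]ethenyl}oxy(trimethyl)silane | C=C(O[Si](C)(C)C)c1ccc(OCOC)cc1OC(C)(C)C#C | intermediate (not isolated)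
6 | 2-bromo-1-[4-(methoxymethoxy)-2-[(2-methylbut-3-yn-2-yl)oxy]phenyl]ethan-1-one | O=C(CBr)c1ccc(OCOC)cc1OC(C)(C)C#C | intermediate
7 | phloroglucinol (benzene-1,3,5-triol) | Oc1cc(O)cc(O)c1 | starting material
8 | 3,5-bis(methoxymethoxy)phenol | Oc1cc(OCOC)cc(OCOC)c1 | intermediate
9 | 2-[3,5-bis(methoxymethoxy)phenoxy]-1-[4-(methoxymethoxy)-2-[(2-methylbut-3-yn-2-yl)oxy]phenyl]ethan-1-one | O=C(COc1cc(OCOC)cc(OCOC)c1)c1ccc(OCOC)cc1OC(C)(C)C#C | intermediate
10 | bis-ether, 1-{3-[3,5-bis(methoxymethoxy)phenoxy]prop-1-en-2-yl}-4-(methoxymethoxy)-2-[(2-methylbut-3-yn-2-yl)oxy]benzene | C=C(COc1cc(OCOC)cc(OCOC)c1)c1ccc(OCOC)cc1OC(C)(C)C#C | intermediate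
11 | ortho-quinone methide, (6Z)-2-{3-[3,5-bis(methoxymethoxy)phenoxy]prop-1-en-2-yl}-5-(methoxymethoxy)-6-(3-methylbut-2-en-1-ylidene)cyclohexa-2,4-dien-1-one | C=C(COc1cc(OCOC)cc(OCOC)c1)C1=CC=C(OCOC)/C(=C/C=C(C)C)C1=O | intermediate (not isolated)
12 | chromenyl allyl ether, 8-{3-[3,5-bis(methoxymethoxy)phenoxy]prop-1-en-2-yl}-5-(methoxymethoxy)-2,2-dimethyl-2H-chromene | C=C(COc1cc(OCOC)cc(OCOC)c1)c1ccc(OCOC)c2c1OC(C)(C)C=C2 | intermediate (not isolated)
13 | 3,5-bis(methoxymethoxy)-2-{2-[5-(methoxymethoxy)-2,2-dimethyl-2H-chromen-8-yl]prop-2-en-1-yl}phenol | C=C(Cc1c(O)cc(OCOC)cc1OCOC)c1ccc(OCOC)c2c1OC(C)(C)C=C2 | intermediate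
14 | 8-{3-[2-methoxy-4,6-bis(methoxymethoxy)phenyl]prop-1-en-2-yl}-5-(methoxymethoxy)-2,2-dimethyl-2H-chromene | C=C(Cc1c(OC)cc(OCOC)cc1OCOC)c1ccc(OCOC)c2c1OC(C)(C)C=C2 | intermediate
15 | 2-{(2R)-3-[2-methoxy-4,6-bis(methoxymethoxy)phenyl]-2-[5-(methoxymethoxy)-2,2-dimethyl-2H-chromen-8-yl]propyl}-4,4,5,5-tetramethyl-1,3,2-dioxaborolane | CC1(C)OB(C[C@H](Cc2c(OC)cc(OCOC)cc2OCOC)c2ccc(OCOC)c3c2OC(C)(C)C=C3)OC1(C)C | intermediate
16 | (2R)-3-[2-methoxy-4,6-bis(methoxymethoxy)phenyl]-2-[5-(methoxymethoxy)-2,2-dimethyl-2H-chromen-8-yl]propan-1-ol | OC[C@H](Cc1c(OC)cc(OCOC)cc1OCOC)c1ccc(OCOC)c2c1OC(C)(C)C=C2 | intermediate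
17 | 4-[(2R)-3-hydroxy-2-(5-hydroxy-2,2-dimethyl-2H-chromen-8-yl)propyl]-5-methoxybenzene-1,3-diol | OC[C@H](Cc1c(OC)cc(O)cc1O)c1ccc(O)c2c1OC(C)(C)C=C2 | intermediate
18 | (3R)-3-(5-hydroxy-2,2-dimethyl-2H-chromen-8-yl)-5-methoxy-3,4-dihydro-2H-chromen-7-ol | COc1cc(O)cc2c1C[C@H](c1ccc(O)c3c1OC(C)(C)C=C3)CO2 | target

**Step count**

Total: 12 steps. Longest linear sequence: 11 steps (1 → 2 → 4 → 6 → 9 → 10 → 13 → 14 → 15 → 16 → 17 → 18, that is steps 1, 2, 3, 5, 6, 7, 8, 9, 10, 11 and 12). Step 4 is a one-step side branch.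

**Steps most likely to fail**

Step 7. The two rearrangements may not share a temperature window. During the longer heating that the ring-A shift needs, material may be lost by thermal degradation, by addition of the freed phenol across the 1,1-disubstituted alkene, or by homolysis of the allyl ether C–O bond. The fallback separates the two events and builds ring D first on a robust ketone. It sets out from 4, which is heated alone (xylene or DMF, about 140 °C) so that the propargyl ether rearranges and cyclises to 1-[5-(methoxymethoxy)-2,2-dimethyl-2H-chromen-8-yl]ethan-1-one F1. Treatment with LiN(SiMe3)2 and Me3SiCl gives the trimethylsilyl enol ether F2 (not isolated), and NBS converts it into the bromoketone F3. Displacement with 8 and K2CO3 in acetone gives the aryloxy ketone F4, and Wittig methylenation gives the chromenyl allyl ether, at which point the fallback comes back to the route at 12. Compound 12 is then heated by itself in PhNEt2, as a single aromatic Claisen rearrangement on a substrate that no longer carries an alkyne, to give 13.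

Step 9. Facial selectivity may be poor, or insertion slow, at an alkene flanked by an ortho-substituted aryl group and a 2,6-disubstituted benzyl group; cobalt hydride isomerisation of the alkene into conjugation is a second risk. The fallback sets C3 by dynamic kinetic resolution instead of by alkene insertion. It sets out from 14, which is hydroborated with 9-BBN in THF to the B-alkyl-9-borabicyclononane F5 (not isolated) and oxidised with H2O2 and NaOH to the racemic primary alcohol F6. Dess–Martin periodinane buffered with NaHCO3 gives the racemic α-aryl aldehyde F7. Hydrogenation of F7 with a RuCl2(chiral diphosphine)(chiral 1,2-diamine) catalyst and KOtBu in i-PrOH under H2 should reduce the matched enantiomer of the aldehyde while the base racemises the α-aryl centre. The catalyst antipode is chosen for R, and the carbonyl-selective catalyst leaves the chromene alkene alone. The fallback comes back to the route at 16.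

Step 12. With three acidic phenols present, the betaine may be consumed unproductively and intermolecular etherification through the C7 or C4' phenol may compete with ring closure. The fallback activates the alcohol before the phenols are unmasked and closes ring C by base-mediated alkylation. It sets out from 16, which with MsCl and Et3N in CH2Cl2 at 0 °C gives the primary methanesulfonate F8. Dilute HCl in MeOH at 40 °C removes the three MOM groups to give the triphenol methanesulfonate F9. K2CO3 in dilute acetone then lets the C8a phenoxide displace the sulfonate (6-exo-tet), which comes back to the route at 18.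

**Further compounds**

F1 | step 7 | 1-[5-(methoxymethoxy)-2,2-dimethyl-2H-chromen-8-yl]ethan-1-one | CC(=O)c1ccc(OCOC)c2c1OC(C)(C)C=C2
F2 | step 7 | {1-[5-(methoxymethoxy)-2,2-dimethyl-2H-chromen-8-yl]ethenyl}oxy(trimethyl)silane | C=C(O[Si](C)(C)C)c1ccc(OCOC)c2c1OC(C)(C)C=C2
F3 | step 7 | 2-bromo-1-[5-(methoxymethoxy)-2,2-dimethyl-2H-chromen-8-yl]ethan-1-one | O=C(CBr)c1ccc(OCOC)c2c1OC(C)(C)C=C2
F4 | step 7 | 2-[3,5-bis(methoxymethoxy)phenoxy]-1-[5-(methoxymethoxy)-2,2-dimethyl-2H-chromen-8-yl]ethan-1-one | O=C(COc1cc(OCOC)cc(OCOC)c1)c1ccc(OCOC)c2c1OC(C)(C)C=C2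
F5 | step 9 | 9-{3-[2-methoxy-4,6-bis(methoxymethoxy)phenyl]-2-[5-(methoxymethoxy)-2,2-dimethyl-2H-chromen-8-yl]propyl}-9-borabicyclo[3.3.1]nonane (racemic) | C1CCC2CCCC1B2CC(Cc1c(OC)cc(OCOC)cc1OCOC)c1ccc(OCOC)c2c1OC(C)(C)C=C2
F6 | step 9 | racemic 3-[2-methoxy-4,6-bis(methoxymethoxy)phenyl]-2-[5-(methoxymethoxy)-2,2-dimethyl-2H-chromen-8-yl]propan-1-ol | OCC(Cc1c(OC)cc(OCOC)cc1OCOC)c1ccc(OCOC)c2c1OC(C)(C)C=C2
F7 | step 9 | racemic 3-[2-methoxy-4,6-bis(methoxymethoxy)phenyl]-2-[5-(methoxymethoxy)-2,2-dimethyl-2H-chromen-8-yl]propanal | O=CC(Cc1c(OC)cc(OCOC)cc1OCOC)c1ccc(OCOC)c2c1OC(C)(C)C=C2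
F8 | step 12 | (2R)-3-[2-methoxy-4,6-bis(methoxymethoxy)phenyl]-2-[5-(methoxymethoxy)-2,2-dimethyl-2H-chromen-8-yl]propyl methanesulfonate | CS(=O)(=O)OC[C@H](Cc1c(OC)cc(OCOC)cc1OCOC)c1ccc(OCOC)c2c1OC(C)(C)C=C2
F9 | step 12 | (2R)-3-(2,4-dihydroxy-6-methoxyphenyl)-2-(5-hydroxy-2,2-dimethyl-2H-chromen-8-yl)propyl methanesulfonate | CS(=O)(=O)OC[C@H](Cc1c(OC)cc(O)cc1O)c1ccc(O)c2c1OC(C)(C)C=C2
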